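Assumption: atoms carry ent-kaurane numbers throughout. Compound 8 (C1 carbinol) and compounds 24–26 (C15 carbinol) are carried as epimer mixtures because both centres are oxidised later, and their SMILES leave those centres open.

## Analysis of the target

CNP0530135.1 is a 6,7-seco-ent-kaurane of the spirolactone type. Ring A (C1–C5, C10) is a 4,4-dimethylcyclohex-2-enone, joined through the spiro carbon C10 to a δ-lactone (C10, C20, O, C7, C8, C9). The lactone is fused along C8–C9 to the bicyclo[3.2.1]octane of ring C (C8, C9, C11–C14) and ring D (C8, C14, C13, C16, C15).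

There are six stereocentres: C5, C10, C9, C8, C13 and C16. C6 on C5 and C20 on C10 are cis on ring A. On the lactone, C11 and C14 lie on the face of C1, and H9 and C15 on the face of C5. C13 follows from C8 through the bridge. At C16 the hydroxyl is exo (syn to the one-carbon bridge C14) and the methyl endo.

The sensitive groups are:
- the C7/C15 1,3-dicarbonyl on quaternary C8, which nucleophiles can cleave by retro-Claisen reaction;
- the tertiary α-ketol C15/C16, which can undergo an acyloin shift to a bicyclo[2.2.2]octane;
- the enone, and the free primary C6 hydroxyl close to C1.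

The difficulty lies in three quaternary carbons (C4, C10, C8), two of which flank C9, and in two neighbouring one-carbon arms that must end differently: C6 as a free alcohol, C20 as the lactone oxygen carrier.

The strategy rests on one feature. C6–C5–C10–C20 are four contiguous carbons with C6 and C20 cis, and C10 also carries C9 next to the C1 carbonyl. This is the pattern of a cyclobutene fused to the α,β-bond of a 2-carboxycyclohexenone whose carboxyl carbon is C9.

## Retrosynthetic reasoning

**C2=C3 and the silyl groups (32 from 31 from 29).** The ring A double bond is introduced last. In 29 the C1 ketone is the only enolisable carbonyl, because C7 and C15 sit between quaternary C8 and fully substituted C16, so the regiochemistry of dehydrogenation is automatic. An earlier enone would not survive the hydride, radical and metal hydride steps.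

**C16–O (29 from 27).** The tertiary ketol is traced to the exocyclic 15-oxo-16-ene. Hydrogen-atom transfer to C17 followed by oxygen capture at C16 installs the methyl and the hydroxyl in one operation, with oxygen entering from the open exo face.

**Ring D, C13–C16 and C15–C16 (27 from 26 from 24 from 22 and 23).** Cutting C13–C16 leads to a 1,6-enyne: a vinyl radical at C16 closes 5-exo onto C13 of a ring C alkene. The alkyne carbons C16 and C17 come from 23, added to a C15 aldehyde on C8. C15 stays oxygenated throughout, so no allylic oxidation is needed.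

**Ring C, C9–C11 and C8–C14 (22 from 20 and 21).** Both bonds are cut at once as a Diels–Alder reaction of the C8=C9 bond of a spirolactone with 21. Suprafacial addition puts C11 and C14 on the same lactone face and makes C8 quaternary. The symmetrical diene raises no regiochemical question. The forward reaction needs a doubly activated dienophile, so C8 must carry the future C15 as a formyl group.

**C8–C15 (20 from 19 from 17 and 18, 17 from 15).** The formyl carbon is attached to the unsaturated lactone by halogenation at C8 and cross-coupling with 18, followed by oxidation.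

**Lactone C20–O bond and the C6=C20 bond (15 from 14 from 11).** Cleavage of the cyclobutene releases both arms at once. They are told apart without protecting-group selectivity, because only the C20 hydroxyl can close a six-membered lactone onto the Z-enoate; the C6 hydroxyl remains and is silylated.

**C8=C9 (11 from 9 and 10, 9 from 8 from 7).** The ester carbon C9 of 7 is brought to the aldehyde level and olefinated Z-selectively. The C1 ketone is regenerated in the same oxidation, so it needs no protecting group.

**C10–C20 and C5–C6 (7 from 5 and 6).** The cyclobutene is cut back to the enone ester 5 and 6. The [2+2] photocycloaddition creates quaternary C10 and sets C5, and the cis ring fusion fixes their relation. Only the absolute face has to be controlled.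

**The photosubstrate (5 from 3 from 1 and 2).** Carbomethoxylation and dehydrogenation by selenoxide elimination.

## Alternatives that were turned down

**Alternative 1:** Rings C and D are cut at C13–C14 and C8–C15.
- Forward step: a secondary radical at C13 adds to the exocyclic carbon C14 of an α-methylene spirolactone, closing ring C in the 6-endo mode. The resulting C8 radical closes 5-exo-dig onto an alkyne to give the 15-methylene bicyclo[3.2.1]octane A1.
- For: one chain reaction makes two rings and the C8 quaternary centre. The first addition is polarity-matched, and no halogenation or cross-coupling at C8 is needed. On these points it is stronger than the chosen plan.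
- Against: the side chain with the iodide and the alkyne must be attached to C9 with stereocontrol beforehand, which needs a separate fragment. A1 also has ring D at the wrong oxidation pattern (methylene on C15, CH2 at C16), so ozonolysis, methylation and hydroxylation at C16 must follow on a substrate whose C1 ketone is still masked.
- Comparison: the chosen plan sets C9 and C8 together in one suprafacial cycloaddition and reaches the C15 ketone and C16 carbinol without enolate chemistry.

**Alternative 2:** Ring A and the C8–C9 bond are cut together.
- Forward step: an excited dioxinone (C7, C8, C1) adds across a tethered C9=C10 alkene, forming C1–C10 and C8–C9 and giving the 6-4-6 adduct A2. Retro-aldol opening of the cyclobutane then frees the C1 ketone and the C7 carboxyl.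
- For: the most hindered bond (C8–C9) and quaternary C10 form intramolecularly, and the C1/C7 dicarbonyl relation comes for free. It is stronger than the chosen plan in making C8–C9 directly.
- Against: A2 requires a long open-chain substrate that already holds C5, C13, the gem-dimethyl group and three differentiated oxygens. The alkene geometry decides C9, and face selection rests on C5 alone. After fragmentation C8 still needs two further C–C bonds.
- Comparison: the chosen photoreaction uses a symmetrical gas and a three-step substrate, and defers C8–C9 to a reliable olefination.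

**Alternative 3:** The C5–C10 bond is made by a 1,2-shift.
- Forward step: a Lewis acid opens a C10–C20 epoxide at C10 while the C1–C5 bond of a five-membered carbinol ring migrates to C10, giving the ring A ketone A3.
- For: the shift is stereospecific, avoids photochemistry and ozone, and delivers the two arms on C10 already differentiated (free C20 hydroxyl, protected C9 oxygen). On arm differentiation it is stronger than the chosen plan, which differentiates C20 and C6 by ring size of lactonisation instead.
- Against: C5 and the epoxide are two independent stereocontrol events. Migration of the C1–C5 bond must beat that of C1–C2, although C5 carries an inductively deactivating silyloxymethyl group. A3 is only ring A; C9 still has to be oxidised and olefinated.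
- Comparison: the chosen plan reaches a comparable stage in seven steps from commodity chemicals, with the C5/C10 relation guaranteed by the cis ring fusion.

Key step: step 3

## Route

Step 1
Reactants: 1 4,4-dimethylcyclohexan-1-one; 2 dimethyl carbonate
Product: 3 methyl 5,5-dimethyl-2-oxocyclohexane-1-carboxylate
Conditions: NaH, THF, reflux; aq. HCl work-up
Reagents that add atoms: none
Why: Claisen-type carbomethoxylation of the ketone enolate; the symmetrical ketone gives one regioisomer and deprotonation of the β-keto ester drives the equilibrium.

Step 2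
Reactants: 3 methyl 5,5-dimethyl-2-oxocyclohexane-1-carboxylate
Product: 5 methyl 3,3-dimethyl-6-oxocyclohex-1-ene-1-carboxylate, via α-phenylselanyl keto ester 4 (not isolated)
Conditions: PhSeCl, pyridine, CH2Cl2, 0 °C; then 30% H2O2, 0 °C to rt
Reagents that add atoms: none
Why: Selenenylation of the β-keto ester at the doubly activated carbon and syn selenoxide elimination; the only β-hydrogens are on the ring CH2, so the endocyclic enone is the sole product.

Step 3
Reactants: 5 methyl 3,3-dimethyl-6-oxocyclohex-1-ene-1-carboxylate; 6 acetylene
Product: 7 methyl (1S,6R)-5,5-dimethyl-2-oxobicyclo[4.2.0]oct-7-ene-1-carboxylate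
Conditions: HC≡CH (saturated), chiral 1,3,2-oxazaborolidine (from a diarylprolinol and 2,4,6-trifluorophenylboronic acid) activated with AlBr3 (50 mol%), CH2Cl2, −75 °C, hν (366 nm)
Reagents that add atoms: none
Why: Proposed new method: the closest known reactions are the direct-irradiation enone–alkyne [2+2] photocycloaddition (racemic) and the AlBr3-activated oxazaborolidine-catalysed enone–olefin [2+2] photocycloaddition, and this step merges the two. Coordination of the boron Lewis acid to the C1 carbonyl of 5 shifts the enone absorption to longer wavelength, so that at 366 nm essentially only the complex is excited and the racemic background is suppressed. The excited complex, a triplet after intersystem crossing, bonds first from C5 to acetylene and leaves a 1,4-biradical with one spin at C10, stabilised by both carbonyls, and a vinyl radical at C20; spin inversion and C10–C20 recombination close the four-membered ring. This cyclobutene is the only ring formed and can only close cis to the six-membered ring, so the C5/C10 relation (C6 and C20 syn) is fixed by the ring fusion. The absolute configuration at C5 and C10 is set by the catalyst, whose aryl groups cover one face of the bound enone; the enantiomer of the amino alcohol is chosen to deliver the (1S,6R) adduct. The step needs enantioface selectivity and a single addition: acetylene is symmetrical, so no regiochemistry arises, and the β,γ-unsaturated ketone 7 does not absorb at 366 nm, which protects it from 1,3-acyl shift. The open point is that C10 bears an ester and no hydrogen, so the two-point binding that orients simple enones on this catalyst is unavailable and the ester carbonyl may compete for boron.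

Step 4
Reactants: 7 methyl (1S,6R)-5,5-dimethyl-2-oxobicyclo[4.2.0]oct-7-ene-1-carboxylate
Product: 8 cis-fused 1-(hydroxymethyl)-5,5-dimethylbicyclo[4.2.0]oct-7-en-2-ol (ring fusion as in 7; epimers at the carbinol carbon)
Conditions: LiAlH4, THF, 0 °C
Reagents that add atoms: none
Why: Hydride reduction of ester and ketone to the 1,3-diol; the isolated cyclobutene is inert and the new carbinol centre is removed in step 5.

Step 5
Reactants: 8 cis-fused 1-(hydroxymethyl)-5,5-dimethylbicyclo[4.2.0]oct-7-en-2-ol
Product: 9 cis-fused 5,5-dimethyl-2-oxobicyclo[4.2.0]oct-7-ene-1-carbaldehyde (ring fusion as in 7)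
Conditions: (COCl)2, DMSO, CH2Cl2, −78 °C; Et3N, −78 to 0 °C
Reagents that add atoms: none
Why: Double Swern oxidation; the β-keto aldehyde has a quaternary α-carbon (C10), so it cannot enolise or epimerise, and C1 returns to the ketone level it keeps until step 17.

Step 6
Reactants: 9 cis-fused 5,5-dimethyl-2-oxobicyclo[4.2.0]oct-7-ene-1-carbaldehyde; 10 methyl 2-[bis(2,2,2-trifluoroethoxy)phosphoryl]acetate
Product: 11 methyl (Z)-3-(5,5-dimethyl-2-oxobicyclo[4.2.0]oct-7-en-1-yl)prop-2-enoate (ring fusion as in 7)
Conditions: KN(SiMe3)2, 18-crown-6, THF, −78 °C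
Reagents that add atoms: none
Why: Still–Gennari olefination; the aldehyde is far more electrophilic than the hindered C1 ketone, and fast elimination from the trifluoroethyl phosphonate adduct gives the Z-enoate (C7 cis to C10) needed for lactonisation.

Step 7
Reactants: 11 methyl (Z)-3-(5,5-dimethyl-2-oxobicyclo[4.2.0]oct-7-en-1-yl)prop-2-enoate
Product: 14 hydroxy spirolactone 7-(hydroxymethyl)-8,8-dimethyl-2-oxaspiro[5.5]undec-4-ene-3,11-dione (C6 arm cis to C20), via keto dialdehyde 12 (not isolated), via diol enoate 13 (not isolated)
Conditions: O3, CH2Cl2, −78 °C (indicator end point); PPh3; LiAlH(OtBu)3, THF, −78 to −20 °C; then PPTS (cat.), PhH, 50 °C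
Reagents that add atoms: ozone, [O-][O+]=O
Why: Ozonolysis cuts the strained, electron-rich cyclobutene in preference to the electron-poor enoate and gives the two cis formyl arms, which LiAlH(OtBu)3 reduces much faster than the hindered C1 ketone or the enoate; with a single hydride it cannot deliver a second one from the C20 alkoxide. Only the C20 hydroxyl can close a six-membered lactone onto the Z-ester (the C6 hydroxyl would need a seven-membered ring), so transesterification tells the two arms apart.

Step 8
Reactants: 14 hydroxy spirolactone
Product: 15 7-[(tert-butyldimethylsilyloxy)methyl]-8,8-dimethyl-2-oxaspiro[5.5]undec-4-ene-3,11-dione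
Conditions: TBSCl, imidazole, DMF, rt
Reagents that add atoms: tert-butyldimethylsilyl chloride, CC(C)(C)[Si](C)(C)Cl
Why: Silylation of the only hydroxyl; the bulky silyl ether removes the risk of oxa-Michael addition of O6 to C9 and later enlarges the C5 face of the lactone.

Step 9
Reactants: 15 silyl ether
Product: 17 4-bromo-7-[(tert-butyldimethylsilyloxy)methyl]-8,8-dimethyl-2-oxaspiro[5.5]undec-4-ene-3,11-dione (bromine on C8), via trans-dibromide 16 (not isolated)
Conditions: Br2, CH2Cl2, NaHCO3 (solid), 0 °C, dark; then Et3N, 0 °C to rt
Reagents that add atoms: bromine, BrBr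
Why: Bromination–dehydrobromination of the α,β-unsaturated δ-lactone: anti addition across C8=C9, then base removes the acidic C8 hydrogen and expels the C9 bromide, so bromine remains on C8.

Step 10
Reactants: 17 α-bromo lactone; 18 (tributylstannyl)methanol
Product: 19 4-(hydroxymethyl)-7-[(tert-butyldimethylsilyloxy)methyl]-8,8-dimethyl-2-oxaspiro[5.5]undec-4-ene-3,11-dione
Conditions: Pd(PPh3)4 (5 mol%), dioxane, 90 °C
Reagents that add atoms: none
Why: Stille coupling of an α-bromo enoate with a hydroxymethylstannane (oxidative addition to zerovalent palladium, transfer of the CH2OH group, reductive elimination) attaches C15 to C8; ketone, lactone and silyl ether are inert.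

Step 11
Reactants: 19 hydroxymethyl lactone
Product: 20 7-[(tert-butyldimethylsilyloxy)methyl]-8,8-dimethyl-3,11-dioxo-2-oxaspiro[5.5]undec-4-ene-4-carbaldehyde
Conditions: Dess–Martin periodinane, CH2Cl2, 0 °C to rt; used at once
Reagents that add atoms: none
Why: Oxidation of the primary allylic alcohol to the 2-formyl unsaturated lactone; C10 is quaternary, so the product has no γ-hydrogen and cannot tautomerise to a dienol.

Step 12
Reactants: 20 formyl lactone; 21 buta-1,3-diene
Product: 22 tricyclic formyl lactone: spirolactone cis-fused at C8–C9 to a cyclohexene (C12=C13), CHO (C15) on C8, C11 and C14 on the lactone face of C1, C1 ketone, C6 silyl ether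
Conditions: buta-1,3-diene (excess), ZnCl2, CH2Cl2, −78 to 0 °C, sealed tube
Reagents that add atoms: none
Why: Lewis-acid-promoted Diels–Alder reaction of an alkylidene 1,3-dicarbonyl dienophile; ZnCl2 chelates the formyl and lactone carbonyls and makes C9 strongly electrophilic despite its neopentyl position. Suprafacial addition puts C11 and C14 cis and makes C8 quaternary. The diene should approach C8=C9 past the flat C1 carbonyl and not past C5, which carries the silyloxymethyl arm and adjoins the gem-dimethyl carbon, and this sets C9 and C8 relative to C10.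

Step 13
Reactants: 22 tricyclic formyl lactone; 23 ethynylmagnesium bromide
Product: 24 propargylic alcohol: 22 with CH(OH)C≡CH (C15, C16, C17) in place of CHO on C8 (C15 epimers)
Conditions: THF, −78 °C; aq. NH4Cl
Reagents that add atoms: none
Why: Grignard addition to the aldehyde, which reacts far faster at −78 °C than the hindered C1 ketone or the lactone; the cold quench avoids retro-aldol loss of the new side chain, and the C15 configuration is irrelevant.

Step 14
Reactants: 24 propargylic alcohol
Product: 26 tetracyclic allylic alcohol: bicyclo[3.2.1]octane with C16=C17 exocyclic methylene and C15 hydroxyl (C15 epimers), via vinylstannane 25 (not isolated)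
Conditions: Bu3SnH, AIBN, PhH (0.02 M), 80 °C; then TsOH·H2O, CH2Cl2, 0 °C
Reagents that add atoms: none
Why: Stannyl-radical 1,6-enyne cyclisation: Bu3Sn adds to the terminal alkyne carbon C17, the C16 vinyl radical closes 5-exo-trig onto C13, and the C12 radical is reduced by Bu3SnH. The bridge can only form on the ring C face that carries C15, which sets C13. Ipso protonation then removes tin and leaves the exocyclic methylene.

Step 15
Reactants: 26 tetracyclic allylic alcohol
Product: 27 tetracyclic enone: 15-oxo-16-ene with C1 ketone, 7,20-lactone and C6 silyl ether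
Conditions: Dess–Martin periodinane, CH2Cl2, rt
Reagents that add atoms: none
Why: Oxidation of the secondary allylic alcohol; both C15 epimers converge on the exocyclic enone.

Step 16
Reactants: 27 tetracyclic enone
Product: 29 ketol: 16-hydroxy-16-methyl-15-ketone (hydroxyl exo, syn to C14) with C1 ketone and C6 silyl ether, via C16 hydroperoxide 28 (not isolated)
Conditions: Mn(dpm)3 (dpm = dipivaloylmethanate, cat.), PhSiH3, O2 (1 atm), i-PrOH/CH2Cl2, 0 °C; then P(OEt)3
Reagents that add atoms: dioxygen, O=O
Why: Mukaiyama-type hydration of an enone: a manganese hydride transfers a hydrogen atom to C17, the tertiary α-keto radical at C16 captures O2, and the phosphite reduces the hydroperoxide. Oxygen enters from the exo face, away from the three-carbon bridge (C9, C11, C12), which gives the exo hydroxyl and endo methyl; the saturated C1 ketone is untouched.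

Step 17
Reactants: 29 ketol
Product: 31 protected enone: C2=C3 enone with C16 trimethylsilyl ether and C6 tert-butyldimethylsilyl ether, via bis(trimethylsilyl) enol ether 30 (not isolated)
Conditions: TMSOTf, Et3N, CH2Cl2, 0 °C; then Pd(OAc)2, MeCN, rt
Reagents that add atoms: trimethylsilyl trifluoromethanesulfonate, C[Si](C)(C)OS(=O)(=O)C(F)(F)F
Why: Saegusa–Ito dehydrogenation; C1 is the only enolisable carbonyl (C15 and C7 have no α-hydrogen), so soft enolisation gives the C1=C2 silyl enol ether alone, and palladium diacetate (divalent palladium) forms the C2=C3 enone by β-hydride loss from C3. Rapid silylation of the tertiary hydroxyl keeps the α-ketol from acyloin shift.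

Step 18
Reactants: 31 protected enone
Product: 32 CNP0530135.1
Conditions: HF·pyridine, THF, 0 °C to rt
Reagents that add atoms: none
Why: Fluoride-mediated cleavage of both silyl ethers under mildly acidic conditions that spare the enone, the lactone and the α-ketol.

## Compound list

1 | 4,4-dimethylcyclohexan-1-one | CC1(C)CCC(=O)CC1 | starting material
2 | dimethyl carbonate | COC(=O)OC | starting material
3 | methyl 5,5-dimethyl-2-oxocyclohexane-1-carboxylate (racemic, keto–enol mixture) | COC(=O)C1CC(C)(C)CCC1=O | intermediate
4 | methyl 5,5-dimethyl-2-oxo-1-(phenylselanyl)cyclohexane-1-carboxylate (racemic) | COC(=O)C1([Se]c2ccccc2)CC(C)(C)CCC1=O | intermediate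
5 | methyl 3,3-dimethyl-6-oxocyclohex-1-ene-1-carboxylate | COC(=O)C1=CC(C)(C)CCC1=O | intermediate
6 | acetylene | C#C | starting material
7 | methyl (1S,6R)-5,5-dimethyl-2-oxobicyclo[4.2.0]oct-7-ene-1-carboxylate | CC1(C)CCC(=O)[C@]2(C(=O)OC)C=C[C@H]12 | intermediate
8 | cis-fused 1-(hydroxymethyl)-5,5-dimethylbicyclo[4.2.0]oct-7-en-2-ol, ring fusion as in 7, carbinol epimers | CC1(C)CCC(O)[C@]2(CO)C=C[C@H]12 | intermediate
9 | cis-fused 5,5-dimethyl-2-oxobicyclo[4.2.0]oct-7-ene-1-carbaldehyde, ring fusion as in 7 | CC1(C)CCC(=O)[C@]2(C=O)C=C[C@H]12 | intermediate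
10 | methyl 2-[bis(2,2,2-trifluoroethoxy)phosphoryl]acetate | COC(=O)CP(=O)(OCC(F)(F)F)OCC(F)(F)F | starting material
11 | methyl (Z)-3-(5,5-dimethyl-2-oxobicyclo[4.2.0]oct-7-en-1-yl)prop-2-enoate, ring fusion as in 7 | CC1(C)CCC(=O)[C@]2(/C=C\C(=O)OC)C=C[C@H]12 | intermediate
12 | methyl (Z)-3-(1,2-diformyl-3,3-dimethyl-6-oxocyclohexyl)prop-2-enoate, formyl groups cis | CC1(C)CCC(=O)[C@](/C=C\C(=O)OC)(C=O)[C@@H]1C=O | intermediate
13 | methyl (Z)-3-[1,2-bis(hydroxymethyl)-3,3-dimethyl-6-oxocyclohexyl]prop-2-enoate, hydroxymethyl groups cis | CC1(C)CCC(=O)[C@](/C=C\C(=O)OC)(CO)[C@@H]1CO | intermediate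
14 | 7-(hydroxymethyl)-8,8-dimethyl-2-oxaspiro[5.5]undec-4-ene-3,11-dione, CH2OH cis to the lactone CH2O | CC1(C)CCC(=O)[C@]2(COC(=O)C=C2)[C@@H]1CO | intermediate
15 | 7-[(tert-butyldimethylsilyloxy)methyl]-8,8-dimethyl-2-oxaspiro[5.5]undec-4-ene-3,11-dione | CC1(C)CCC(=O)[C@]2(COC(=O)C=C2)[C@@H]1CO[Si](C)(C)C(C)(C)C | intermediate
16 | trans-4,5-dibromo-7-[(tert-butyldimethylsilyloxy)methyl]-8,8-dimethyl-2-oxaspiro[5.5]undecane-3,11-dione | CC1(C)CCC(=O)[C@]2(COC(=O)C(Br)C2Br)[C@@H]1CO[Si](C)(C)C(C)(C)C | intermediate
17 | 4-bromo-7-[(tert-butyldimethylsilyloxy)methyl]-8,8-dimethyl-2-oxaspiro[5.5]undec-4-ene-3,11-dione | CC1(C)CCC(=O)[C@]2(COC(=O)C(Br)=C2)[C@@H]1CO[Si](C)(C)C(C)(C)C | intermediate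
18 | (tributylstannyl)methanol | CCCC[Sn](CO)(CCCC)CCCC | starting material
19 | 4-(hydroxymethyl)-7-[(tert-butyldimethylsilyloxy)methyl]-8,8-dimethyl-2-oxaspiro[5.5]undec-4-ene-3,11-dione | CC1(C)CCC(=O)[C@]2(COC(=O)C(CO)=C2)[C@@H]1CO[Si](C)(C)C(C)(C)C | intermediate
20 | 7-[(tert-butyldimethylsilyloxy)methyl]-8,8-dimethyl-3,11-dioxo-2-oxaspiro[5.5]undec-4-ene-4-carbaldehyde | CC1(C)CCC(=O)[C@]2(COC(=O)C(C=O)=C2)[C@@H]1CO[Si](C)(C)C(C)(C)C | intermediate
21 | buta-1,3-diene | C=CC=C | starting material
22 | tricyclic formyl lactone (spirolactone cis-fused to cyclohex-12-ene, C15 formyl on C8, C1 ketone, C6 silyl ether) | CC1(C)CCC(=O)[C@]2(COC(=O)[C@@]3(C=O)CC=CC[C@H]32)[C@@H]1CO[Si](C)(C)C(C)(C)C | intermediate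
23 | ethynylmagnesium bromide | C#C[Mg]Br | starting material
24 | propargylic alcohol (22 with CH(OH)C≡CH on C8, C15 epimers) | CC1(C)CCC(=O)[C@]2(COC(=O)[C@@]3(C(O)C#C)CC=CC[C@H]32)[C@@H]1CO[Si](C)(C)C(C)(C)C | intermediate
25 | vinylstannane (bicyclo[3.2.1]octane with C16=C17H–SnBu3, C15 hydroxyl) | CC1(C)CCC(=O)[C@]2(COC(=O)[C@@]34C[C@@H](CC[C@H]32)C(=C[Sn](CCCC)(CCCC)CCCC)C4O)[C@@H]1CO[Si](C)(C)C(C)(C)C | intermediate
26 | tetracyclic allylic alcohol (15-hydroxy-16-ene, C15 epimers) | CC1(C)CCC(=O)[C@]2(COC(=O)[C@@]34C[C@@H](CC[C@H]32)C(=C)C4O)[C@@H]1CO[Si](C)(C)C(C)(C)C | intermediate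
27 | tetracyclic enone (15-oxo-16-ene) | CC1(C)CCC(=O)[C@]2(COC(=O)[C@@]34C[C@@H](CC[C@H]32)C(=C)C4=O)[C@@H]1CO[Si](C)(C)C(C)(C)C | intermediate
28 | C16 hydroperoxide (16-hydroperoxy-16-methyl-15-ketone, OOH exo) | CC1(C)CCC(=O)[C@]2(COC(=O)[C@@]34C[C@@H](CC[C@H]32)[C@](C)(OO)C4=O)[C@@H]1CO[Si](C)(C)C(C)(C)C | intermediate
29 | ketol (16-hydroxy-16-methyl-15-ketone, OH exo; C1 ketone; C6 silyl ether) | CC1(C)CCC(=O)[C@]2(COC(=O)[C@@]34C[C@@H](CC[C@H]32)[C@](C)(O)C4=O)[C@@H]1CO[Si](C)(C)C(C)(C)C | intermediate
30 | bis(trimethylsilyl) compound (C1=C2 trimethylsilyl enol ether, C16 trimethylsilyl ether, C6 tert-butyldimethylsilyl ether) | CC1(C)CC=C(O[Si](C)(C)C)[C@]2(COC(=O)[C@@]34C[C@@H](CC[C@H]32)[C@](C)(O[Si](C)(C)C)C4=O)[C@@H]1CO[Si](C)(C)C(C)(C)C | intermediate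
31 | protected enone (C2=C3 enone, C16 trimethylsilyl ether, C6 tert-butyldimethylsilyl ether) | CC1(C)C=CC(=O)[C@]2(COC(=O)[C@@]34C[C@@H](CC[C@H]32)[C@](C)(O[Si](C)(C)C)C4=O)[C@@H]1CO[Si](C)(C)C(C)(C)C | intermediate
32 | CNP0530135.1 | CC1(C)C=CC(=O)[C@]2(COC(=O)[C@@]34C[C@@H](CC[C@H]32)[C@](C)(O)C4=O)[C@@H]1CO | target

## Step count and least certain steps

Total: 18 steps. Longest linear sequence: 18 steps, from 1.

**Step 3 (key step, proposed new method).** Enantioface selection may be poor, because the enone has no α-hydrogen for two-point binding and the ester carbonyl can compete for boron. The uncatalysed racemic reaction may also compete, and acetylene may react with the Lewis acid.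
- Fallback: a chiral ester auxiliary and separation of diastereomers, using known reaction types. It sets out from 3 and returns at 8.
- Transesterification of 3 with (−)-8-phenylmenthol (DMAP, toluene, reflux) should give 8-phenylmenthyl keto ester F1.
- Selenenylation to the phenylselanyl ester F2 and selenoxide elimination as in step 2 should give the auxiliary enone ester F3.
- Direct irradiation of F3 with acetylene (CH2Cl2, −78 °C, Pyrex-filtered light) should give the cis-fused adducts. The (1S,6R) diastereomer F4 is separated by chromatography or crystallisation, so any level of induction is enough; the antipodal auxiliary is used if the sense is reversed.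
- LiAlH4 reduction of F4 as in step 4 gives 8 and returns the auxiliary.

**Step 12.** Facial selectivity may be poor if the diene also approaches past C5, and the formyl-ene may react as an oxadiene.
- Fallback: reagent control instead of substrate control. The 1,3-dicarbonyl of 20 is chelated by Cu(OTf)2 carrying a C2-symmetric tert-butyl bis(oxazoline) ligand of the matched hand, so that the ligand blocks the C5 face. It starts from 20 and returns at 22; no new compound is made (F0).

**Step 14.** The vinyl radical may attack C12 (6-exo) to give the bicyclo[2.2.2]octane, the homoallyl radical may rearrange at low tin hydride concentration, or the vinyl radical may be reduced before it cyclises.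
- Fallback: a palladium hydride reductive enyne cyclisation (Pd2(dba)3·CHCl3, AcOH, Et3SiH, toluene). Hydropalladation places palladium on C16, syn carbopalladation is limited by geometry to C13, and the silane cleaves the C12–Pd bond. It starts from 24 and returns at 26; no new compound is made (F0).

**Step 7.** The C1 ketone may be partly reduced, and the cis dialdehyde may cyclise or epimerise at C5 before reduction.
- Fallback: reduce everything and re-oxidise C1. It starts from 11 and returns at 15.
- Ozonolysis with NaBH4 work-up should give triol enoate F5, which lactonises through the primary C20 hydroxyl (faster than the hindered secondary C1 hydroxyl) to dihydroxy spirolactone F6.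
- TBSCl silylates the primary hydroxyl selectively to give silyl ether alcohol F7, and Dess–Martin oxidation of the C1 carbinol gives 15.

**Step 9.** Addition of bromine to the electron-poor, neopentyl-flanked C8=C9 bond may be slow, and acid-catalysed bromination at C2 of the ketone may compete.
- Fallback: a conjugate addition–aldol–elimination sequence that avoids the halide. It starts from 15 and returns at 19, bypassing 17.
- Me2AlSePh adds to C9, and the aluminium enolate is trapped with formaldehyde to give seleno aldol adduct F8.
- H2O2 then eliminates the selenoxide to restore C8=C9 and give 19.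

## Further compounds

F1 | step 3 | (1R,2S,5R)-5-methyl-2-(2-phenylpropan-2-yl)cyclohexyl 5,5-dimethyl-2-oxocyclohexane-1-carboxylate | CC1(C)CCC(=O)C(C1)C(=O)O[C@@H]1C[C@H](C)CC[C@H]1C(C)(C)c1ccccc1
F2 | step 3 | (1R,2S,5R)-5-methyl-2-(2-phenylpropan-2-yl)cyclohexyl 5,5-dimethyl-2-oxo-1-(phenylselanyl)cyclohexane-1-carboxylate | CC1(C)CCC(=O)C(C1)([Se]c1ccccc1)C(=O)O[C@@H]1C[C@H](C)CC[C@H]1C(C)(C)c1ccccc1
F3 | step 3 | (1R,2S,5R)-5-methyl-2-(2-phenylpropan-2-yl)cyclohexyl 3,3-dimethyl-6-oxocyclohex-1-ene-1-carboxylate | CC1(C)CCC(=O)C(=C1)C(=O)O[C@@H]1C[C@H](C)CC[C@H]1C(C)(C)c1ccccc1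
F4 | step 3 | (1R,2S,5R)-5-methyl-2-(2-phenylpropan-2-yl)cyclohexyl (1S,6R)-5,5-dimethyl-2-oxobicyclo[4.2.0]oct-7-ene-1-carboxylate | CC1(C)CCC(=O)[C@]2(C(=O)O[C@@H]3C[C@H](C)CC[C@H]3C(C)(C)c3ccccc3)C=C[C@H]12
F0 | step 12 | none | none
F0 | step 14 | none | none
F5 | step 7 | methyl (Z)-3-[6-hydroxy-1,2-bis(hydroxymethyl)-3,3-dimethylcyclohexyl]prop-2-enoate, hydroxymethyl groups cis, C1 carbinol epimers | CC1(C)CCC(O)[C@](/C=C\C(=O)OC)(CO)[C@@H]1CO
F6 | step 7 | 11-hydroxy-7-(hydroxymethyl)-8,8-dimethyl-2-oxaspiro[5.5]undec-4-en-3-one, carbinol epimers | CC1(C)CCC(O)[C@]2(COC(=O)C=C2)[C@@H]1CO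
F7 | step 7 | 7-[(tert-butyldimethylsilyloxy)methyl]-11-hydroxy-8,8-dimethyl-2-oxaspiro[5.5]undec-4-en-3-one, carbinol epimers | CC1(C)CCC(O)[C@]2(COC(=O)C=C2)[C@@H]1CO[Si](C)(C)C(C)(C)C
F8 | step 9 | 7-[(tert-butyldimethylsilyloxy)methyl]-4-(hydroxymethyl)-8,8-dimethyl-5-(phenylselanyl)-2-oxaspiro[5.5]undecane-3,11-dione, mixture at C8 and C9 | CC1(C)CCC(=O)[C@]2(COC(=O)C(CO)C2[Se]c2ccccc2)[C@@H]1CO[Si](C)(C)C(C)(C)C
A1 | alternative 1 | 15-methylene bicyclo[3.2.1]octane spirolactone with C1 dioxolane and C6 silyl ether | CC1(C)CCC5(OCCO5)[C@]2(COC(=O)[C@@]34C[C@@H](CC[C@H]32)CC4=C)[C@@H]1CO[Si](C)(C)C(C)(C)C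
A2 | alternative 2 | cis-anti-cis 6-4-6 dioxinone photoadduct with cyclobutane C1, C8, C9, C10 | CC1(C)OC(=O)[C@@H]2[C@@H](CC[C@H](COCc3ccc(OC)cc3)C(C)=C)[C@@]3(COC(C)=O)[C@H](CO[Si](C)(C)C(C)(C)C)C(C)(C)CC[C@@]23O1
A3 | alternative 3 | ring A ketone with quaternary C10 bearing C20H2OH and C9H2O-PMB and with the C6 silyl ether | CC1(C)CCC(=O)[C@@](CO)(COCc2ccc(OC)cc2)[C@@H]1CO[Si](C)(C)C(C)(C)C
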